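The numbers are invented; the flask was simulated.

In a closed flask like north nothing leaves, so every unit of starting material stays free, sits in target, or has passed to a side product. I reckon north by hand and leave the other set-ups unreckoned.

| flask | starting material | coupling partner | time | remark |
|---|---|---|---|---|
| north | 0.050 M | 0.0750 M | 12 h | everything together in a closed stirred flask, run for 12 h |
| south-east | 0.050 M | 0.0750 M |  | a single well-mixed tank run continuously and read at steady state, 12 h in it on average |
| south | 0.050 M | 0.0750 M (fed, over 12.0 h) | 12 h | all but coupling partner at the start; coupling partner goes in evenly over 12.0 h, the run ends at 12 h |
| west | 0.050 M (fed, over 12.0 h) | 0.0750 M | 12 h | a stirred flask in which starting material is dosed at a steady rate over 12.0 h without added volume, worked up at 12 h |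

- the set-up with the highest share of target in all that became target or side product A or side product B, at the outlet or at the end ("none" if the first two lie within 2 percentage points) (north / south-east / south / west / none)
- share of target in all that became target or side product A or side product B, at the outlet or at the end, north
- share of target in all that became target or side product A or side product B, at the outlet or at the end, south-east
- share of target in all that became target or side product A or side product B, at the outlet or at the end, south
- share of target in all that became target or side product A or side product B, at the outlet or at the end, west

- percent here means starting material units held: one side product B counts as two
- two of one species on the left: rate k times its square, two consumed each time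
- the stated concentrations are those of everything mixed, before any reaction; amounts are the same in each set-up
- the feed brings no volume worth counting
- run time (north): 12 h

    starting material → side product A (k1 = 0.0029 /min)
    2 starting material → side product B (k2 = 0.014 /M/min)
    coupling partner → decomposed reagent (k3 = 0.0069 /min)
    starting material + coupling partner ⇌ target (K4 = 190 /M, k4 = 0.26 /M/min)

1. If the coupling stood at equilibrium, target per free starting material would be the equilibrium constant times the free coupling partner. That is 14 at the start, but 0.0991 after 12 h if decay thins the reagent. You would then expect little target at the end.

2. Now the objection. Target falls apart with a release constant, the forward constant over the equilibrium constant: 0.00137 /min. Its half-life of 8.43 h is longer than the reagent's 1.7 h, so target lags behind that equilibrium and I drop the estimate.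

3. How much target forms? At the start, decay takes 0.53 of the reagent per unit of coupling, and side product A takes 0.15 of the starting material per unit of coupling. If a unit of target must win both races, the peak is about 56.9 %.

4. Plain release after one reagent half-life leaves 24.4 % of the charge as target. But released partners can meet again. Released reagent decays, so its level is about release times target over the decay constant, 0.00564 M, which is high because I use peak target.

5. Recapture is then pseudo-first-order at 0.00147 /min, against 0.0029 /min towards side product A. The dimerisation stays smaller, even at the full charge. So the free ratio, free starting material per target, is release over the sum of those two rates, 0.313, and target drains at that ratio times 0.0029 /min.

6. Target then ends near 32.4 %, and the share in north is 36.0 %.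

The forecast names north as best, with 38 %, 30 %, 22 % and 19 % for north, south-east, south and west, since “target forms best when both partners start together at high concentration”.

The simulation gives 39.5 %, 30.2 %, 21.7 % and 19.2 % in that order, so north is best. At 12.0 h north holds 34.0 % target and 14.0 % free starting material, with 4.03 % of its coupling partner left. With that reagent level, the release constant gives a free ratio of 0.371, and the flask shows 0.412. The same flask charged with 0.13 M coupling partner keeps 3.19 % of it, which gives 0.344, and it shows 0.336.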